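## Retrosynthetic overview

1. Locants: unit A = C1 (ketone), C2–C3 (epoxide), C4 (ketal carbon), C5 (bonded to C4'), C7 (Cl), C8 (OH); unit B = C1' (carbinol), C2'–C3' (epoxide), C4' (O,C-quaternary carbon), C4a', C5' (aryl ether carbon), C7' (Cl), C8' (OH). Target ⇐ acid global deprotection ⇐ ring B epoxidation (anti to OTBS, convex face) ⇐ CBS reduction of the C1' enone of a hexacyclic core.
2. Core ⇐ one fluoride-triggered operation on a (Z)-ene-1,4-dione that carries a 2-(trimethylsilyl)aryl triflate: aryne C4a'≡C5' plus C4'=O ([2+2]; bonds C4a'–C4' and O–C5'; carbocycle of unit B) → benzoxete → o-quinone methide → hetero-Diels–Alder with the peri C4=O (dihydrofuran and 1,3-dioxine rings; stereocentres C4 and C4').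
3. Enabling feature: the 4H-1,3-benzodioxine ring C4–O–C5'–C4a'–C4'–O of the 2,8-dioxabicyclo[3.2.1]octane core is the formal adduct of an aryne (C4a'≡C5') with two carbonyls. C4=O and the C5 acyl group are peri on ring A, the acyl chain sits ortho (C8a') to the aryne on ring B, and the C2–C3 epoxide next to C4 steers the facial outcome.
4. The (Z)-ene-1,4-dione comes from oxidative opening of a 2,5-diarylfuran (a temporary ring that fixes the cis geometry and masks the dione) ⇐ Suzuki coupling of an enantioenriched ring A epoxy ketone bromide (from 1,5-dihydroxynaphthalene; asymmetric phase-transfer epoxidation sets the absolute configuration) with a furyl boronate of the ring B silyl triflate (from 4-chlororesorcinol; retro-Brook differentiation of the two phenols).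
5. Ring order: naphthalenone ketal of unit A → ring A epoxide → furan (temporary) → in the key step the unit B carbocycle, then the dihydrofuran and dioxine rings → ring B epoxide.

Key step: step 14

Remark on the chemistry (assumption): the cinchonidinium salt of step 5 is assumed to deliver the (2R,3S) epoxide; if the sense of induction is opposite, the pseudoenantiomeric N-benzylcinchoninium chloride is used instead. Primed and unprimed locants are those defined in line 1 of the overview.

## Route

Step 1
Reactants: 1 naphthalene-1,5-diol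
Product: 3 5-hydroxy-4,4-dimethoxynaphthalen-1(4H)-one, via 4-methoxynaphthalene-1,5-diol 2 (not isolated)
Conditions: PhI(OAc)2 (2.1 equiv), MeOH, 0 °C → rt
Reagents that add atoms: methanol CO (two equivalents)
Why: Oxidative dearomatisation of a para-unsubstituted naphthol (para-methoxylation to 2, then a second oxidation to the quinone monoketal) should stop at the monoketal because the remaining phenol ring is deactivated by the new carbonyl, and the symmetry of 1 leaves no regiochemical choice.

Step 2
Reactants: 3 5-hydroxy-4,4-dimethoxynaphthalen-1(4H)-one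
Product: 4 8-bromo-5-hydroxy-4,4-dimethoxynaphthalen-1(4H)-one
Conditions: NBS, MeCN, 0 °C
Reagents that add atoms: N-bromosuccinimide O=C1CCC(=O)N1Br
Why: Electrophilic aromatic bromination should go para to the free phenol, which is the future C5, peri to the ketone.

Step 3
Reactants: 4 8-bromo-5-hydroxy-4,4-dimethoxynaphthalen-1(4H)-one
Product: 5 8-bromo-6-chloro-5-hydroxy-4,4-dimethoxynaphthalen-1(4H)-one
Conditions: NCS, DMF, 40 °C
Reagents that add atoms: N-chlorosuccinimide O=C1CCC(=O)N1Cl
Why: Electrophilic aromatic chlorination can only take the one remaining phenol-activated position, ortho to the hydroxyl (future C7).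

Step 4
Reactants: 5 8-bromo-6-chloro-5-hydroxy-4,4-dimethoxynaphthalen-1(4H)-one
Product: 6 8-bromo-6-chloro-4,4-dimethoxy-5-(methoxymethoxy)naphthalen-1(4H)-one
Conditions: MOMCl, iPr2NEt, CH2Cl2, 0 °C → rt
Reagents that add atoms: chloromethyl methyl ether COCCl
Why: O-alkylation of the phenol gives a methoxymethyl ether that tolerates base, fluoride, oxidants and palladium and falls in the final acid step.

Step 5
Reactants: 6 8-bromo-6-chloro-4,4-dimethoxy-5-(methoxymethoxy)naphthalen-1(4H)-one
Product: 7 (2R,3S)-8-bromo-6-chloro-2,3-epoxy-4,4-dimethoxy-5-(methoxymethoxy)-3,4-dihydronaphthalen-1(2H)-one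
Conditions: t-BuOOH, N-benzylcinchonidinium chloride (10 mol%), aq. NaOH (cat.), toluene, 0 °C
Reagents that add atoms: tert-butyl hydroperoxide CC(C)(C)OO
Why: Asymmetric Weitz–Scheffer epoxidation under chiral phase-transfer catalysis, in which the chiral ion pair delivers the peroxide to one enantiotopic face of the planar enone ketal, sets C2 and C3 (cis by the ring) and with them the absolute configuration of the whole route.

Step 6
Reactants: 8 4-chlorobenzene-1,3-diol
Product: 9 4-bromo-6-chlorobenzene-1,3-diol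
Conditions: NBS, MeCN, −10 °C
Reagents that add atoms: N-bromosuccinimide O=C1CCC(=O)N1Br
Why: Electrophilic bromination of the resorcinol should go to C6, which is ortho/para to both hydroxyls and less hindered than C2.

Step 7
Reactants: 9 4-bromo-6-chlorobenzene-1,3-diol
Product: 10 4-bromo-6-chloro-2-iodobenzene-1,3-diol
Conditions: I2, NaHCO3, THF/H2O, 0 °C
Reagents that add atoms: iodine II
Why: Phenol iodination takes the position between the two hydroxyls, the only activated site left.

Step 8
Reactants: 10 4-bromo-6-chloro-2-iodobenzene-1,3-diol; 11 furan-2-boronic acid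
Product: 12 4-bromo-6-chloro-2-(furan-2-yl)benzene-1,3-diol
Conditions: Pd(dppf)Cl2 (5 mol%), K2CO3, dioxane/H2O, 60 °C
Reagents that add atoms: none
Why: Suzuki–Miyaura coupling, in which the C–I bond should undergo oxidative addition far faster than C–Br and C–Cl, so that only the 2-position is arylated.

Step 9
Reactants: 12 4-bromo-6-chloro-2-(furan-2-yl)benzene-1,3-diol
Product: 16 4-chloro-2-(furan-2-yl)-3-hydroxy-6-(trimethylsilyl)phenyl trifluoromethanesulfonate, via bis(trimethylsilyl) ether 13 (not isolated), via lithium aryloxide 14 (not isolated), via silyl ether triflate 15 (not isolated)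
Conditions: HMDS, THF, reflux, concentrate; then n-BuLi, THF, −78 °C; then Tf2O, −78 °C → rt; aq. citric acid work-up
Reagents that add atoms: hexamethyldisilazane C[Si](C)(C)N[Si](C)(C)C; trifluoromethanesulfonic anhydride O=S(=O)(OS(=O)(=O)C(F)(F)F)C(F)(F)F
Why: One-pot O-silylation, bromine–lithium exchange and retro-Brook 1,3-O→C silyl shift, in which only the oxygen ortho to the lithiated carbon gives up its silyl group, so that this aryloxide alone is triflated and the other phenol is released on work-up.

Step 10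
Reactants: 16 4-chloro-2-(furan-2-yl)-3-hydroxy-6-(trimethylsilyl)phenyl trifluoromethanesulfonate
Product: 17 4-chloro-2-(furan-2-yl)-3-(methoxymethoxy)-6-(trimethylsilyl)phenyl trifluoromethanesulfonate
Conditions: MOMCl, iPr2NEt, CH2Cl2, 0 °C → rt
Reagents that add atoms: chloromethyl methyl ether COCCl
Why: O-alkylation of the free phenol under amine base, which leaves the silyl triflate untouched.

Step 11
Reactants: 17 4-chloro-2-(furan-2-yl)-3-(methoxymethoxy)-6-(trimethylsilyl)phenyl trifluoromethanesulfonate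
Product: 18 4-chloro-3-(methoxymethoxy)-2-[5-(4,4,5,5-tetramethyl-1,3,2-dioxaborolan-2-yl)furan-2-yl]-6-(trimethylsilyl)phenyl trifluoromethanesulfonate
Conditions: [Ir(OMe)(cod)]2 (1.5 mol%), 4,4'-di-tert-butyl-2,2'-bipyridine (3 mol%), B2pin2, THF, 50 °C
Reagents that add atoms: bis(pinacolato)diboron CC1(C)OB(OC1(C)C)B1OC(C)(C)C(C)(C)O1
Why: Iridium-catalysed C–H borylation should select the free α-position of the furan, since the only arene C–H lies between SiMe3 and Cl and is sterically blocked.

Step 12
Reactants: 7 (2R,3S)-8-bromo-6-chloro-2,3-epoxy-4,4-dimethoxy-5-(methoxymethoxy)-3,4-dihydronaphthalen-1(2H)-one; 18 furyl boronate of the ring B silyl triflate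
Product: 19 2,5-diarylfuran (furan C5 on C5 of the unit A epoxy ketone ketal; furan C2 on C8a' of the ring B silyl triflate arene)
Conditions: Pd(dppf)Cl2 (5 mol%), K3PO4, THF/H2O, 45 °C
Reagents that add atoms: none
Why: Suzuki–Miyaura coupling at the aryl bromide, which should react in preference to the aryl triflate flanked by SiMe3 and furyl and to the aryl chlorides, under a fluoride-free base that leaves the aryne precursor intact.

Step 13
Reactants: 19 2,5-diarylfuran
Product: 20 (Z)-ene-1,4-dione aryne precursor (C5–C4'(=O)–C3'H=C2'H–C1'(=O)–C8a')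
Conditions: mCPBA (1.1 equiv), NaHCO3, CH2Cl2, 0 °C, dark
Reagents that add atoms: 3-chloroperbenzoic acid OOC(=O)c1cccc(Cl)c1
Why: Peracid oxidative ring opening of a 2,5-diarylfuran gives the cis-ene-1,4-dione, with the Z geometry dictated by the ring it comes from.

Step 14
Reactants: 20 (Z)-ene-1,4-dione aryne precursor
Product: 24 hexacyclic enone core (C1 dimethyl ketal; ring A epoxide; C4/C4' bis-ketal; C1' ketone; C2'=C3'; two MOM ethers), via aryne 21 (not isolated), via benzoxete 22 (not isolated), via quinone methide 23 (not isolated)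
Conditions: CsF (3 equiv), MeCN/THF (0.005 M), rt, dark
Reagents that add atoms: none
Why: Proposed new method: fluoride removes SiMe3 from C5' and triflate leaves C4a' to give aryne 21, whose C4' carbonyl (held over the triple bond by the Z-ene-dione) adds across it with O to the remote carbon C5' and C4' to C4a'; this [2+2] closes the six-membered carbocycle of unit B (C8a'–C1'–C2'–C3'–C4'–C4a') together with the strained benzoxete 22, and the closest known reaction type is the aryne/aldehyde or aryne/formamide [2+2] followed by 4π opening to an o-quinone methide and its [4+2] capture by a second C=O to give a 4H-1,3-benzodioxine, not yet shown for a tethered ketone. Strain-driven retro-4π opening of 22 should give the 4-aryl-1,5-naphthoquinone (o-quinone methide) 23, and the peri C4=O of ring A, within contact distance of C4', should then act as the 2π partner of an intramolecular hetero-Diels–Alder reaction that closes the five-membered dihydrofuran ring (C4–O–C4'–C5–C4a, by the O–C4' bond) and the six-membered 1,3-dioxine ring (C4–O–C5'–C4a'–C4'–O, by the O–C4 bond), driven by rearomatisation of ring B. The new stereocentres C4 and C4' are set together, because the quinone methide oxygen must reach C4 on the face anti to the adjacent C2–C3 epoxide and the bicyclo[3.2.1] constraint then fixes C4'. The two rotamers about the C5–C4' bond of 23 interconvert and only the one that places the C5' oxygen anti to the epoxide can close, so both should funnel to one diastereomer. The step needs regioselective aryne trapping, secured by the three-atom Z tether from C8a' (which allows only the C4'–C4a'/O–C5' mode) and by the electronic preference for attack at the aryne carbon remote from the C8a' acyl group, and it needs intramolecular capture to outrun fluoride addition and bimolecular aryne reactions, secured by high dilution.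

Step 15
Reactants: 24 hexacyclic enone core
Product: 25 (1'R)-allylic alcohol (C1'–OH on the face of unit B opposite to the bridging oxygen)
Conditions: (S)-2-methyl-CBS-oxazaborolidine (20 mol%), catecholborane, toluene, −78 °C; aq. work-up
Reagents that add atoms: none
Why: Corey–Bakshi–Shibata reduction under reagent control, with the aryl carbon C8a' (flanked by the peri OMOM group) as the large group and the vinyl carbon C2' as the small one, should deliver hydride to the face that gives the (1'R) alcohol with 1,2-selectivity.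

Step 16
Reactants: 25 (1'R)-allylic alcohol
Product: 26 (1'R)-tert-butyldimethylsilyl ether
Conditions: TBSCl, imidazole, DMF, 40 °C
Reagents that add atoms: tert-butyldimethylsilyl chloride CC(C)(C)[Si](C)(C)Cl
Why: Silylation under non-Lewis-acidic conditions spares the ketal and MOM groups, removes the hydroxyl directing effect and adds bulk on the concave face.

Step 17
Reactants: 26 (1'R)-tert-butyldimethylsilyl ether
Product: 27 bis-epoxide silyl ether (ring B epoxide syn to the bridging oxygen and anti to OTBS)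
Conditions: dimethyldioxirane, acetone/CH2Cl2, 0 °C → rt
Reagents that add atoms: dimethyldioxirane CC1(C)OO1
Why: Dioxirane epoxidation of the cis-alkene should take the convex face, because the opposite face is blocked by the ring A aryl group on C4' and by the silyl ether on C1', which sets C2' and C3' syn to the bridging oxygen and trans to the C1' oxygen.

Step 18
Reactants: 27 bis-epoxide silyl ether
Product: 28 target CNP0289684.3
Conditions: TFA/H2O/CH2Cl2, 0 °C → rt; NaHCO3 work-up
Reagents that add atoms: water O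
Why: Acid hydrolysis cleaves the dimethyl ketal to the C1 ketone, both methoxymethyl ethers and the silyl ether in one operation, while the epoxides (each flanked by an electron-poor carbon) and the rigid bicyclic aryl ketal should resist ionisation.

## Compound list

1 | naphthalene-1,5-diol | Oc1cccc2c(O)cccc12 | starting material
2 | 4-methoxynaphthalene-1,5-diol | COc1ccc(O)c2cccc(O)c12 | intermediate
3 | 5-hydroxy-4,4-dimethoxynaphthalen-1(4H)-one | COC1(OC)c2c(O)cccc2C(=O)C=C1 | intermediate
4 | 8-bromo-5-hydroxy-4,4-dimethoxynaphthalen-1(4H)-one | COC1(OC)c2c(O)ccc(Br)c2C(=O)C=C1 | intermediate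
5 | 8-bromo-6-chloro-5-hydroxy-4,4-dimethoxynaphthalen-1(4H)-one | COC1(OC)c2c(O)c(Cl)cc(Br)c2C(=O)C=C1 | intermediate
6 | 8-bromo-6-chloro-4,4-dimethoxy-5-(methoxymethoxy)naphthalen-1(4H)-one | COC1(OC)c2c(OCOC)c(Cl)cc(Br)c2C(=O)C=C1 | intermediate
7 | (2R,3S)-8-bromo-6-chloro-2,3-epoxy-4,4-dimethoxy-5-(methoxymethoxy)-3,4-dihydronaphthalen-1(2H)-one | COC1(OC)c2c(OCOC)c(Cl)cc(Br)c2C(=O)[C@@H]2O[C@H]12 | intermediate
8 | 4-chlorobenzene-1,3-diol | Oc1ccc(Cl)c(O)c1 | starting material
9 | 4-bromo-6-chlorobenzene-1,3-diol | Oc1c(Br)cc(Cl)c(O)c1 | intermediate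
10 | 4-bromo-6-chloro-2-iodobenzene-1,3-diol | Oc1c(Br)cc(Cl)c(O)c1I | intermediate
11 | furan-2-boronic acid | OB(O)c1ccco1 | starting material
12 | 4-bromo-6-chloro-2-(furan-2-yl)benzene-1,3-diol | Oc1c(Br)cc(Cl)c(O)c1-c1ccco1 | intermediate
13 | 4-bromo-6-chloro-2-(furan-2-yl)-1,3-bis(trimethylsilyloxy)benzene | C[Si](C)(C)Oc1c(Br)cc(Cl)c(O[Si](C)(C)C)c1-c1ccco1 | intermediate
14 | lithium 4-chloro-2-(furan-2-yl)-6-(trimethylsilyl)-3-(trimethylsilyloxy)phenolate | [Li+].[O-]c1c([Si](C)(C)C)cc(Cl)c(O[Si](C)(C)C)c1-c1ccco1 | intermediate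
15 | 4-chloro-2-(furan-2-yl)-6-(trimethylsilyl)-3-(trimethylsilyloxy)phenyl trifluoromethanesulfonate | FC(F)(F)S(=O)(=O)Oc1c([Si](C)(C)C)cc(Cl)c(O[Si](C)(C)C)c1-c1ccco1 | intermediate
16 | 4-chloro-2-(furan-2-yl)-3-hydroxy-6-(trimethylsilyl)phenyl trifluoromethanesulfonate | FC(F)(F)S(=O)(=O)Oc1c([Si](C)(C)C)cc(Cl)c(O)c1-c1ccco1 | intermediate
17 | 4-chloro-2-(furan-2-yl)-3-(methoxymethoxy)-6-(trimethylsilyl)phenyl trifluoromethanesulfonate | FC(F)(F)S(=O)(=O)Oc1c([Si](C)(C)C)cc(Cl)c(OCOC)c1-c1ccco1 | intermediate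
18 | 4-chloro-3-(methoxymethoxy)-2-[5-(4,4,5,5-tetramethyl-1,3,2-dioxaborolan-2-yl)furan-2-yl]-6-(trimethylsilyl)phenyl trifluoromethanesulfonate | FC(F)(F)S(=O)(=O)Oc1c([Si](C)(C)C)cc(Cl)c(OCOC)c1-c1ccc(B2OC(C)(C)C(C)(C)O2)o1 | intermediate
19 | (2R,3S)-6-chloro-8-{5-[3-chloro-2-(methoxymethoxy)-6-(trifluoromethylsulfonyloxy)-5-(trimethylsilyl)phenyl]furan-2-yl}-2,3-epoxy-4,4-dimethoxy-5-(methoxymethoxy)-3,4-dihydronaphthalen-1(2H)-one | COC1(OC)c2c(OCOC)c(Cl)cc(-c3ccc(o3)-c3c(OS(=O)(=O)C(F)(F)F)c([Si](C)(C)C)cc(Cl)c3OCOC)c2C(=O)[C@@H]2O[C@H]12 | intermediate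
20 | (2R,3S)-6-chloro-8-{(Z)-4-[3-chloro-2-(methoxymethoxy)-6-(trifluoromethylsulfonyloxy)-5-(trimethylsilyl)phenyl]-4-oxobut-2-enoyl}-2,3-epoxy-4,4-dimethoxy-5-(methoxymethoxy)-3,4-dihydronaphthalen-1(2H)-one | COC1(OC)c2c(OCOC)c(Cl)cc(C(=O)/C=C\C(=O)c3c(OS(=O)(=O)C(F)(F)F)c([Si](C)(C)C)cc(Cl)c3OCOC)c2C(=O)[C@@H]2O[C@H]12 | intermediate
21 | aryne from 20 (C4a'≡C5'; Z-ene-1,4-dione and unit A unchanged) | COC1(OC)c2c(OCOC)c(Cl)cc(C(=O)/C=C\C(=O)C3=C(OCOC)C(Cl)=CC#C3)c2C(=O)[C@@H]2O[C@H]12 | intermediate
22 | benzoxete (four-membered ring C4'–O–C5'–C4a' fused to ring B; unit B carbocycle closed; C4' unassigned) | COC1(OC)c2c(OCOC)c(Cl)cc(C3(Oc4cc(Cl)c(OCOC)c5c43)C=CC5=O)c2C(=O)[C@@H]2O[C@H]12 | intermediate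
23 | 4'-(unit A aryl)-7'-chloro-8'-(methoxymethoxy)-1',5'-naphthoquinone (o-quinone methide O=C5'–C4a'=C4') | COC1(OC)c2c(OCOC)c(Cl)cc(C3=C4C(=O)C=C(Cl)C(OCOC)=C4C(=O)C=C3)c2C(=O)[C@@H]2O[C@H]12 | intermediate
24 | hexacyclic enone core: target skeleton with C1 as dimethyl ketal, C8 and C8' as MOM ethers, C1' ketone, C2'=C3' alkene; C4/C4' and ring A epoxide configured as in the target (bridging oxygen syn to the epoxide) | COC1(OC)c2c(OCOC)c(Cl)cc3c2[C@@]2(Oc4cc(Cl)c(OCOC)c5c4[C@]3(O2)C=CC5=O)[C@@H]2O[C@H]12 | intermediate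
25 | (1'R)-allylic alcohol of 24 (C1'–OH trans to the bridging oxygen, cis to the C4'–C5 bond) | COC1(OC)c2c(OCOC)c(Cl)cc3c2[C@@]2(Oc4cc(Cl)c(OCOC)c5c4[C@]3(O2)C=C[C@H]5O)[C@@H]2O[C@H]12 | intermediate
26 | (1'R)-tert-butyldimethylsilyl ether of 25 | COC1(OC)c2c(OCOC)c(Cl)cc3c2[C@@]2(Oc4cc(Cl)c(OCOC)c5c4[C@]3(O2)C=C[C@H]5O[Si](C)(C)C(C)(C)C)[C@@H]2O[C@H]12 | intermediate
27 | bis-epoxide: 26 with the C2'–C3' epoxide syn to the bridging oxygen and trans to OTBS | COC1(OC)c2c(OCOC)c(Cl)cc3c2[C@@]2(Oc4cc(Cl)c(OCOC)c5c4[C@]3(O2)[C@@H]2O[C@@H]2[C@H]5O[Si](C)(C)C(C)(C)C)[C@@H]2O[C@H]12 | intermediate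
28 | CNP0289684.3 | O=C1c2c(O)c(Cl)cc3c2[C@@]2(Oc4cc(Cl)c(O)c5c4[C@]3(O2)[C@@H]2O[C@@H]2[C@H]5O)[C@@H]2O[C@H]12 | target

## Summary

Total step count: 18.
Longest linear sequence: 13 steps (steps 6–11, then 12–18).

Steps most likely to fail:

Step 14 (Proposed new method). What may go wrong: the aryne is consumed by fluoride addition or bimolecular reactions before the tethered ketone closes, or the ene-dione isomerises from Z to E under fluoride so that C4' can no longer reach C4a'. Fallback: this sets out from 6 and 7, uses building block 6 a second time as unit B, and comes back to the route at quinone methide 23 and thereby at 24. Conjugate reduction of 6 with LiBH(s-Bu)3 and trapping of the enolate with PhNTf2 would give the enol triflate F1. Miyaura borylation of 7 (Pd(dppf)Cl2, B2pin2, KOAc) would give the unit A boronate F2. Suzuki–Miyaura coupling of F1 with F2 at the alkenyl triflate would give the coupled bromide F3. A second Miyaura borylation at the remaining aryl bromide would give the boronate F4, and oxidation with NaBO3·4H2O would give the phenol F5. Mild acid (PPTS, wet acetone) should hydrolyse the allylic dimethyl ketal of unit B faster than the epoxide-flanked ketal of unit A, and the resulting 4-aryl-naphthalen-1(2H)-one should tautomerise to the naphthalene-1,5-diol F6. Oxidation of F6 with Ag2O (the known oxidation of naphthalene-1,5-diols to 1,5-naphthoquinones) would generate 23 without any aryne, and 23 should close to 24 as in step 14.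

Step 5. What may go wrong: low or wrong-sense enantiofacial discrimination by the chiral ion pair on this peri-bromo enone ketal. Fallback: this sets out from 6 and comes back at 7, replacing catalyst-controlled epoxidation by a temporary carbinol stereocentre. CBS reduction of 6 with (S)-2-methyl-CBS-oxazaborolidine and catecholborane (aryl large, vinyl small) would give the (R)-allylic alcohol F7. Hydroxyl-directed epoxidation (VO(acac)2, t-BuOOH) would give the syn-epoxy alcohol F8. Oxidation with Dess–Martin periodinane would erase the carbinol centre and give 7.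

Step 15. What may go wrong: poor facial selectivity at C1' (the two faces of the remote enone differ little) or competing conjugate reduction. Fallback: this sets out from 24 and comes back at target 28, using substrate control from an epoxide installed first. Nucleophilic epoxidation of 24 (t-BuOOH, DBU, CH2Cl2) should occur on the convex face and give the epoxy ketone F9. Luche reduction (NaBH4, CeCl3·7H2O, MeOH, −78 °C) should add hydride anti to the epoxide oxygen and give the cis-epoxy alcohol F10. Mitsunobu inversion (4-nitrobenzoic acid, PPh3, DIAD) would give the inverted ester F11, and methanolysis (K2CO3, MeOH) the trans-epoxy alcohol F12. F12 would be deprotected under the conditions of step 18 to 28.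

## Further compounds

F1 | step 14 | 8-bromo-6-chloro-4,4-dimethoxy-5-(methoxymethoxy)-3,4-dihydronaphthalen-1-yl trifluoromethanesulfonate | COC1(OC)c2c(OCOC)c(Cl)cc(Br)c2C(OS(=O)(=O)C(F)(F)F)=CC1
F2 | step 14 | (2R,3S)-6-chloro-2,3-epoxy-4,4-dimethoxy-5-(methoxymethoxy)-8-(4,4,5,5-tetramethyl-1,3,2-dioxaborolan-2-yl)-3,4-dihydronaphthalen-1(2H)-one | COC1(OC)c2c(OCOC)c(Cl)cc(B3OC(C)(C)C(C)(C)O3)c2C(=O)[C@@H]2O[C@H]12
F3 | step 14 | coupled bromide: unit A epoxy ketone ketal bonded at C5 to C4' of 5'-bromo-7'-chloro-1',1'-dimethoxy-8'-(methoxymethoxy)-1',2'-dihydronaphthalene | COC1(OC)c2c(OCOC)c(Cl)cc(C3=CCC(OC)(OC)c4c(OCOC)c(Cl)cc(Br)c34)c2C(=O)[C@@H]2O[C@H]12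
F4 | step 14 | 5'-pinacolboronate of F3 | COC1(OC)c2c(OCOC)c(Cl)cc(C3=CCC(OC)(OC)c4c(OCOC)c(Cl)cc(B5OC(C)(C)C(C)(C)O5)c34)c2C(=O)[C@@H]2O[C@H]12
F5 | step 14 | 5'-phenol of F3 | COC1(OC)c2c(OCOC)c(Cl)cc(C3=CCC(OC)(OC)c4c(OCOC)c(Cl)cc(O)c34)c2C(=O)[C@@H]2O[C@H]12
F6 | step 14 | biaryl naphthalene-1',5'-diol: unit A epoxy ketone ketal bonded at C5 to C4' of 7'-chloro-8'-(methoxymethoxy)naphthalene-1',5'-diol | COC1(OC)c2c(OCOC)c(Cl)cc(-c3ccc(O)c4c(OCOC)c(Cl)cc(O)c34)c2C(=O)[C@@H]2O[C@H]12
F7 | step 5 | (R)-8-bromo-6-chloro-4,4-dimethoxy-5-(methoxymethoxy)-1,4-dihydronaphthalen-1-ol | COC1(OC)c2c(OCOC)c(Cl)cc(Br)c2[C@H](O)C=C1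
F8 | step 5 | syn-epoxy alcohol: 8-bromo-6-chloro-2,3-epoxy-4,4-dimethoxy-5-(methoxymethoxy)-1,2,3,4-tetrahydronaphthalen-1-ol with OH cis to the epoxide and the epoxide configured as in 7 | COC1(OC)c2c(OCOC)c(Cl)cc(Br)c2[C@H](O)[C@@H]2O[C@H]12
F9 | step 15 | epoxy ketone: 24 with the C2'–C3' epoxide syn to the bridging oxygen | COC1(OC)c2c(OCOC)c(Cl)cc3c2[C@@]2(Oc4cc(Cl)c(OCOC)c5c4[C@]3(O2)[C@@H]2O[C@@H]2C5=O)[C@@H]2O[C@H]12
F10 | step 15 | cis-epoxy alcohol: C1' epimer of F12 (OH syn to the ring B epoxide) | COC1(OC)c2c(OCOC)c(Cl)cc3c2[C@@]2(Oc4cc(Cl)c(OCOC)c5c4[C@]3(O2)[C@@H]2O[C@@H]2[C@@H]5O)[C@@H]2O[C@H]12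
F11 | step 15 | 4-nitrobenzoate of F12 (C1' configured as in the target) | COC1(OC)c2c(OCOC)c(Cl)cc3c2[C@@]2(Oc4cc(Cl)c(OCOC)c5c4[C@]3(O2)[C@@H]2O[C@@H]2[C@H]5OC(=O)c6ccc(cc6)[N+](=O)[O-])[C@@H]2O[C@H]12
F12 | step 15 | trans-epoxy alcohol: target with C1 as dimethyl ketal and C8, C8' as MOM ethers | COC1(OC)c2c(OCOC)c(Cl)cc3c2[C@@]2(Oc4cc(Cl)c(OCOC)c5c4[C@]3(O2)[C@@H]2O[C@@H]2[C@H]5O)[C@@H]2O[C@H]12
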